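**Retr osynthetic overview**

1. Ring A (C1–C2–C3–C4–C4a–C8a) is cut at C2–C3. The C1 methyl ketone / C3 aldehyde pair is not prepared as such: it is released from a flat isocoumarin (same atoms, ring oxygen O2 in the place of C2) by adding C2 as methyllithium, and is closed at once by an amine-catalysed asymmetric aldol (enantioselective interrupted Fujimoto–Belleau ring transformation, O-to-CH2 exchange).
2. Enabling feature: the enol-lactone unit C1(=O)–O2–C3=C4, fused to ring B at C4a/C8a and flanked by the peri C8 phenol. After methylation at C1, O2 leaves as the C3 enol(ate), the C8 phenoxide holds the adduct, and the new C1 methyl ketone and C3 aldehyde can only close C2 to C3 (closure from C4 would give a four-membered ring).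
3. Pyranone ring D comes from malonyl dichloride annulation of a C5 acetyl group, which is unambiguous because the lactone carries no second methyl ketone until the last step.
4. The isocoumarin lactone ring comes from rhodium-catalysed, carboxylate-directed C–H annulation of a benzoic acid with vinylene carbonate. Ring B is decorated by Suzuki–Miyaura coupling (C6 phenyl), para-bromination and Stille acetylation (C5).
5. Order of ring formation: ring B (purchased) → lactone ring of the isocoumarin → pyranone ring D → carbocyclic ring A with the C3 stereocenter (last step).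

Key step: step 7

Remark: tetralone numbering is used throughout (C1 ketone, C3 carbinol, C5 pyranonyl, C6 phenyl, C8 phenol; pyranone atoms primed), and the target SMILES is read as the (3S)-alcohol.

**Route**

Step 1
Reactants: 1 4-bromo-2-methoxybenzoic acid; 2 phenylboronic acid
Product: 3 2-methoxy-4-phenylbenzoic acid
Conditions: Pd(PPh3)4 (2 mol %), K2CO3, dioxane/H2O, 90 °C; aq. HCl work-up
Reagents that add atoms: none
Why: Suzuki–Miyaura coupling of an unhindered aryl bromide tolerates the carboxylate and installs the C6 phenyl group; no stereocenter is formed.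

Step 2
Reactants: 3 2-methoxy-4-phenylbenzoic acid
Product: 4 5-bromo-2-methoxy-4-phenylbenzoic acid
Conditions: Br2 (1.05 equiv), AcOH, 23 °C
Reagents that add atoms: bromine (BrBr)
Why: Electrophilic aromatic bromination should go para to the methoxy group and meta to the carboxyl (future C5), the other activated position being wedged between OMe and phenyl; no stereocenter is formed.

Step 3
Reactants: 4 5-bromo-2-methoxy-4-phenylbenzoic acid; 5 vinylene carbonate
Product: 6 5-bromo-8-methoxy-6-phenyl-1H-isochromen-1-one
Conditions: [(C5Me5)Rh(MeCN)3](SbF6)2 (5 mol %), 1,2-dichloroethane, 110 °C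
Reagents that add atoms: none
Why: Carboxylate-directed C–H activation by trivalent rhodium at the only free ortho C–H (acidified by the neighbouring bromine), insertion of vinylene carbonate as an oxidising acetylene equivalent and C–O ring closure should give the 3,4-unsubstituted isocoumarin in a redox-neutral C–H annulation; no stereocenter is formed.

Step 4
Reactants: 6 5-bromo-8-methoxy-6-phenyl-1H-isochromen-1-one; 7 tributyl(1-ethoxyvinyl)stannane
Product: 9 5-acetyl-8-methoxy-6-phenyl-1H-isochromen-1-one, via enol ether 8 (not isolated)
Conditions: Pd2(dba)3 (2.5 mol %), P(t-Bu)3 (10 mol %), CsF, dioxane, 100 °C; then 1 M HCl, THF, 23 °C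
Reagents that add atoms: water (O)
Why: Stille coupling with an acetyl-anion equivalent (bulky electron-rich phosphine for the di-ortho-substituted bromide) followed by mild acid hydrolysis of the enol ether should deliver the C5 methyl ketone while the enol lactone survives; no stereocenter is formed.

Step 5
Reactants: 9 5-acetyl-8-methoxy-6-phenyl-1H-isochromen-1-one; 10 malonyl dichloride
Product: 12 4-hydroxy-6-(8-methoxy-1-oxo-6-phenyl-1H-isochromen-5-yl)-2H-pyran-2-one, via silyl enol ether 11 (not isolated)
Conditions: Me3SiOTf, Et3N, CH2Cl2, 0 °C; then 10, Et2O, −78 to 23 °C; aqueous work-up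
Reagents that add atoms: none
Why: The only enolisable ketone is converted into its silyl enol ether, which is C-acylated by malonyl dichloride and closes through the enol oxygen onto the second acid chloride (known malonyl dichloride annulation of silyl enol ethers to 4-hydroxy-2-pyranones); no stereocenter is formed.

Step 6
Reactants: 12 4-hydroxy-6-(8-methoxy-1-oxo-6-phenyl-1H-isochromen-5-yl)-2H-pyran-2-one
Product: 13 4-hydroxy-6-(8-hydroxy-1-oxo-6-phenyl-1H-isochromen-5-yl)-2H-pyran-2-one
Conditions: BCl3 (3 equiv), CH2Cl2, −78 to 0 °C; H2O quench
Reagents that add atoms: none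
Why: BCl3 chelates the lactone carbonyl and cleaves only the peri (ortho-carbonyl) aryl methyl ether, a standard selective demethylation that leaves both lactones intact; no stereocenter is formed.

Step 7
Reactants: 13 4-hydroxy-6-(8-hydroxy-1-oxo-6-phenyl-1H-isochromen-5-yl)-2H-pyran-2-one
Product: 16 (3S)-3,8-dihydroxy-5-(4-hydroxy-2-oxo-2H-pyran-6-yl)-6-phenyl-3,4-dihydronaphthalen-1(2H)-one (wailupemycin F), via lithium hemiketal 14 (not isolated), via keto-aldehyde 15 (not isolated)
Conditions: LiN(SiMe3)2 (2.1 equiv), THF, 0 °C; MeLi (1.1 equiv), −78 to −40 °C; AcOH, −78 °C, pH 5 buffer work-up; crude 15, trans-4-(tert-butyldimethylsilyloxy)proline (30 mol %; the enantiomer that gives the (3S) product), MeCN (0.02 M), 0 to 23 °C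
Reagents that add atoms: methyllithium ([Li]C)
Why: Proposed new method: an enantioselective interrupted Fujimoto–Belleau ring transformation in which the lactone oxygen O2 of the flat isocoumarin is exchanged for a CH2 group: after LiN(SiMe3)2 has converted the C8 phenol and the pyranone OH into lithium salts (the pyranone is thereby shielded as a vinylogous carboxylate), MeLi adds once to C1, the C8 phenoxide chelates tetrahedral adduct 14, and buffered protonation lets O2 leave as the C3 enol to unveil keto-aldehyde 15. The silyloxyproline then forms an enamine at the C1 methyl ketone (iminium and enamine formation of 2'-hydroxyacetophenones is facile, as in the Kabbe condensation), its C2 terminus adds to the C3 aldehyde activated by the catalyst CO2H, and hydrolysis releases 16. The closest known reactions are the Fujimoto–Belleau conversion of enol lactones, isocoumarins included, into cyclohexenones or 1-naphthols by methyl Grignard addition and base-induced aldol recyclization, and the amino-acid-catalysed intramolecular aldolization of keto-aldehydes and triketones (Hajos–Parrish type, enolexo mode); new are the stop at the aldol level and catalyst control of C3. Ring A closes in the 6-(enolexo)-exo-trig mode (C2 onto C3), the lactone ring having been opened in the same flask. The C3 stereocenter is controlled by the catalyst, whose carboxylic-acid-bound transition state has to deliver C2 to the Re face of the aldehyde, which corresponds to 3S; the catalyst enantiomer that leads to this sense should be assigned on a model substrate. The step needs single methyl addition (secured by the chelated adduct at −78 °C), C2 rather than C4 enolization in the ring closure (only C2 attack gives a six-membered ring, C4 attack would give a four-membered one, so the aldehyde-derived enamine is only a reversible reservoir) and survival of the β-hydroxy ketone against dehydration to the naphthol (weakly acidic medium buffered by the pyranone OH, low temperature, high dilution against intermolecular condensation at pyranone C3').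

**Compound list**

1 | 4-bromo-2-methoxybenzoic acid | COc1cc(Br)ccc1C(=O)O | starting material
2 | phenylboronic acid | OB(O)c1ccccc1 | starting material
3 | 2-methoxy-4-phenylbenzoic acid | COc1cc(-c2ccccc2)ccc1C(=O)O | intermediate
4 | 5-bromo-2-methoxy-4-phenylbenzoic acid | COc1cc(-c2ccccc2)c(Br)cc1C(=O)O | intermediate
5 | vinylene carbonate | O=C1OC=CO1 | starting material
6 | 5-bromo-8-methoxy-6-phenyl-1H-isochromen-1-one | COc1cc(-c2ccccc2)c(Br)c2C=COC(=O)c12 | intermediate
7 | tributyl(1-ethoxyvinyl)stannane | CCCC[Sn](CCCC)(CCCC)C(=C)OCC | starting material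
8 | 5-(1-ethoxyethenyl)-8-methoxy-6-phenyl-1H-isochromen-1-one | CCOC(=C)c1c(-c2ccccc2)cc(OC)c2C(=O)OC=Cc12 | intermediate
9 | 5-acetyl-8-methoxy-6-phenyl-1H-isochromen-1-one | CC(=O)c1c(-c2ccccc2)cc(OC)c2C(=O)OC=Cc12 | intermediate
10 | malonyl dichloride | O=C(Cl)CC(=O)Cl | starting material
11 | 8-methoxy-6-phenyl-5-[1-(trimethylsilyloxy)ethenyl]-1H-isochromen-1-one | C=C(O[Si](C)(C)C)c1c(-c2ccccc2)cc(OC)c2C(=O)OC=Cc12 | intermediate
12 | 4-hydroxy-6-(8-methoxy-1-oxo-6-phenyl-1H-isochromen-5-yl)-2H-pyran-2-one | COc1cc(-c2ccccc2)c(-c2cc(O)cc(=O)o2)c2C=COC(=O)c12 | intermediate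
13 | 4-hydroxy-6-(8-hydroxy-1-oxo-6-phenyl-1H-isochromen-5-yl)-2H-pyran-2-one | Oc1cc(-c2ccccc2)c(-c2cc(O)cc(=O)o2)c2C=COC(=O)c12 | intermediate
14 | trilithium 1-methyl-5-(4-oxido-2-oxo-2H-pyran-6-yl)-6-phenyl-1H-isochromene-1,8-diolate (C1 configuration not controlled) | [Li+].[Li+].[Li+].CC1([O-])OC=Cc2c(-c3cc([O-])cc(=O)o3)c(-c3ccccc3)cc([O-])c12 | intermediate
15 | 6-[3-acetyl-4-hydroxy-2-(2-oxoethyl)-6-phenylphenyl]-4-hydroxy-2H-pyran-2-one | CC(=O)c1c(O)cc(-c2ccccc2)c(-c2cc(O)cc(=O)o2)c1CC=O | intermediate
16 | (3S)-3,8-dihydroxy-5-(4-hydroxy-2-oxo-2H-pyran-6-yl)-6-phenyl-3,4-dihydronaphthalen-1(2H)-one (wailupemycin F) | O=C1C[C@@H](O)Cc2c1c(O)cc(-c1ccccc1)c2-c1cc(O)cc(=O)o1 | target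

**Step count and risks**

Total step count: 7. Longest linear sequence: 7 steps (1 → 16).

Steps most likely to fail:

1. Step 7. Enamine formation at the hindered, hydrogen-bonded aryl methyl ketone may be slower than uncatalysed closure and than β-elimination of water, so that facial control is lost and ring A aromatizes; premature collapse of the methyl adduct with a second methyl addition is the other failure mode. Fallback with known chemistry, setting out from 13 and returning at 16: the methyl addition is kept, keto-aldehyde 15 is isolated after the buffered quench and closed without stereocontrol under the classical conditions of the second Fujimoto–Belleau stage held at the aldol level (pyrrolidine/AcOH, 10 mol %, MeCN, 0 °C). This should give racemic 3,8-dihydroxy-5-(4-hydroxy-2-oxo-2H-pyran-6-yl)-6-phenyl-3,4-dihydronaphthalen-1(2H)-one F1. Because the pyranone OH is a vinylogous carboxylic acid, the racemate is resolved classically with (R)-N,N-dimethyl-1-phenylethylamine: fractional crystallisation separates the ammonium salt of the (3S)-acid F2 (taken from crystals or mother liquor, whichever holds it) from the diastereomeric ammonium salt of the (3R)-acid F3, and cold dilute citric acid liberates 16 from F2.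

2. Step 3. C–H metalation at a position flanked by bromine and the carboxylate may be too slow, so that protodecarboxylation and catalyst decay take over. Fallback, setting out from 3 and returning at 6: the order of annulation and halogenation is reversed. Acid 3, whose ortho C–H is unhindered, is annulated with vinylene carbonate under the same rhodium catalyst to 8-methoxy-6-phenyl-1H-isochromen-1-one F4, and electrophilic bromination para to the methoxy group (NBS, MeCN, 0 °C) then gives 6; here the risk moves to competition by the enol-lactone C4 position.

3. Step 5. The twisted, di-ortho-substituted enol ether may be O-acylated or oligomerized by malonyl dichloride faster than it closes to the pyranone. Fallback, setting out from 9 and returning at 12: the lithium enolate of 9 (LiN(SiMe3)2, 2.2 equiv, THF, −78 °C) is C-acylated with ethyl malonyl chloride to ethyl 5-(8-methoxy-1-oxo-6-phenyl-1H-isochromen-5-yl)-3,5-dioxopentanoate F5, and DBU in toluene at 110 °C closes this 3,5-dioxo ester to the 4-hydroxy-2-pyranone 12 with loss of ethanol.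

Further compounds
F1 | step 7 | racemic 3,8-dihydroxy-5-(4-hydroxy-2-oxo-2H-pyran-6-yl)-6-phenyl-3,4-dihydronaphthalen-1(2H)-one | O=C1CC(O)Cc2c1c(O)cc(-c1ccccc1)c2-c1cc(O)cc(=O)o1
F2 | step 7 | (R)-N,N-dimethyl-1-phenylethylammonium salt of the (3S)-acid (pyranon-4-olate) | C[C@@H]([NH+](C)C)c1ccccc1.O=C1C[C@@H](O)Cc2c1c(O)cc(-c1ccccc1)c2-c1cc([O-])cc(=O)o1
F3 | step 7 | (R)-N,N-dimethyl-1-phenylethylammonium salt of the (3R)-acid (pyranon-4-olate) | C[C@@H]([NH+](C)C)c1ccccc1.O=C1C[C@H](O)Cc2c1c(O)cc(-c1ccccc1)c2-c1cc([O-])cc(=O)o1
F4 | step 3 | 8-methoxy-6-phenyl-1H-isochromen-1-one | COc1cc(-c2ccccc2)cc2C=COC(=O)c12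
F5 | step 5 | ethyl 5-(8-methoxy-1-oxo-6-phenyl-1H-isochromen-5-yl)-3,5-dioxopentanoate | CCOC(=O)CC(=O)CC(=O)c1c(-c2ccccc2)cc(OC)c2C(=O)OC=Cc12
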